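You want to read the flask at 20 h, and your hunch is that it has long stopped moving by then. I agree, and here is my reckoning.

| flask | substrate | coupling partner | remark | time |
|---|---|---|---|---|
| blue | 0.050 M | 3.4 equiv | run made earlier |  |
| green | 0.050 M | 7.5 equiv | run made earlier |  |
| red | 0.025 M | 5 equiv | run made earlier |  |
| flask | 0.050 M | 5.00 equiv |  | 20 h |

| run | time / h | product / % | intermediate / % |
|---|---|---|---|
| blue | 1.33 | 12.0 | 57.9 |
| blue | 2.00 | 15.7 | 68.7 |
| blue | 4.00 | 17.3 | 80.1 |
| blue | 6.00 | 18.2 | 81.6 |
| blue | 10.0 | 18.7 | 81.4 |
| blue | 15.0 | 18.8 | 82.2 |
| green | 1.33 | 22.3 | 47.6 |
| green | 2.00 | 27.6 | 55.5 |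
| green | 4.00 | 32.4 | 65.5 |
| green | 6.00 | 33.7 | 66.0 |
| green | 10.0 | 33.5 | 66.1 |
| green | 15.0 | 33.1 | 66.4 |
| red | 1.33 | 8.9 | 60.2 |
| red | 2.50 | 12.7 | 76.9 |
| red | 5.00 | 15.2 | 84.6 |
| red | 8.00 | 14.4 | 85.0 |
| red | 15.0 | 14.4 | 85.3 |

(readings scatter by 0.3 percentage points)

- what was read earlier has a scatter of 0.3 percentage points, one standard deviation
- the reaction counts as stopped when no species that holds the substrate changes by six tenths of a point or more over the second half of the time

- at 20 h, what has stopped the reaction, if anything has (forward and back rates have come level / all of the substrate has reacted / it is still moving / the coupling partner has run out first)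
- amount of product at 20 h, in percent of the substrate charged
- amount of intermediate at 20 h, in percent of the substrate charged

Take substrate first. Whatever is neither product nor intermediate is still substrate, and at 1.33 h that is 30.1% in blue and 30.1% in green, despite their different partner charges. Blue's fall to 4.00 h reads as a half-life of

0.756 h

So 20 h is far longer than that, about 26.5 half-lives, and I say the flask stops because all of its substrate has reacted.

Now compare the forward and back rates between intermediate and product. From one late reading of each run, c(product) / [c(intermediate) · c(coupling partner)], with free partner taken as charge minus product, reads: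

blue 1.42 /M, green 1.41 /M, red 1.39 /M, mean 1.41 /M

This mean is the balance number: the product-to-intermediate ratio per unit of free partner once the two rates are level. I take the split on the late plateau of the flask to be under thermodynamic control, and reckon:

charge 0.250 M, first ratio 0.352, first product share 26.1%

free partner 0.237 M, ratio 0.334, product 25.0%, intermediate 75.0%

The forecast gives 25% and 75%, the same split as mine, but differs on the stop, naming forward and back rates have come level, since “20 h is well past equilibrium”.

The flask gives 25.0% product and 75.0% intermediate at 20 h, and the stop is that all of the substrate has reacted.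

    coupling partner + intermediate ⇌ product (K = 1.40 /M, k = 0.110 /M/min)
    substrate → intermediate (k = 0.0150 /min)

Substrate in the flask is already down to 0.0123% at 10.0 h. Now use the balance number on a neighbour flask with 20.0 equiv of partner, which keeps 97% of its charge: free partner 0.971 M gives a ratio of 1.37 and a product share of 57.8%. That neighbour stands at 57.6% product at 20.0 h.

The data were generated by integration from invented constants, and the scatter is random.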